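## Structural features

The target is a 1,2-dioxolane (ring atoms O1, O2, C3, C4, C5) in which both oxygen-bearing ring carbons are fully substituted. C3 carries a methyl group and the CH2CO2Me arm (C2, C1); C5 carries a methyl group and a (2R)-2-methyl-8-phenyloctyl chain (C6 to C13, then phenyl); C4 is a plain CH2. There are three stereocentres: C3 (R) and C5 (S) stand 1,3 to each other across C4, with the acetate arm and the C5 methyl on the same ring face, and C7 (R) is a methyl-branched carbon one CH2 away from C5. The O–O bond is the fragile element and rules out hydrogenation, hydrides, low-valent metals and phosphines once it is in place. The ester α-CH2 lies β to a peroxide oxygen, so base can open the ring by elimination, and neither C3 nor C5 has a hydrogen that would allow later epimerisation. The real difficulty is to create two tetrasubstituted C–O stereocentres, each of which must tell a methyl group from a CH2R group; C7 is too remote to help. The plan exploits the C5 methyl: it can be held as the CH2 of a 1,1-disubstituted alkene placed 1,3 to a hydroperoxide on C3. That hydroperoxide is installed with defined configuration by opening, with inversion, an oxetane made of O, C3, C2 and C1, which also frees the C1 oxygen that becomes the ester. The C3 descriptor reads S in 18 and 19 and R in 17, 20 and 21 with unchanged geometry, because only the ranking of the substituents changes.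

## Logic of the disconnections

21 to 19. The ester O–CH3 bond of 21 is cut, and the carboxyl carbon C1 of 20 is then taken down to the CH2OH level of 19. A carboxyl group β to the peroxide oxygen is the most base-sensitive arrangement in the molecule, whereas a primary alcohol passes through peroxide formation and radical chemistry unharmed. The gain is that the C1 oxygen of 19 is the very oxygen an oxetane opening releases, so no protecting group is spent on it. The forward steps must oxidise and methylate without base, reductant or a metal that attacks the O–O bond.

19 to 18. One C–H bond of the C5 methyl group is exchanged for a carbon–iodine bond. Iodine is the trace of an electrophilic ring closure, so this cut turns an inert methyl group into a handle. The forward step needs hydrogen-atom transfer fast enough to beat collapse of the β-peroxy radical to an epoxide.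

18 to 17. The O–C5 bond is cut, which opens the dioxolane and returns the iodomethyl carbon to an alkene CH2. Ring and C5 stereocentre vanish together, leaving an acyclic chain with one oxygen-bearing stereocentre. The forward closure must be Markovnikov and 5-exo, must use the hydroperoxide and not the hydroxyl, and must choose an alkene face under the sole influence of C3. The C1 hydroxyl of 17 is left free on purpose. Masking it beside the more acidic hydroperoxide would cost at least two steps, its only mode of attack is a slower six-membered closure, and no protecting group would enlarge the size difference at C3 that governs the facial choice.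

17 to 16. The bond between C3 and the peroxide oxygen is cut and C3 is reconnected to the C1 oxygen. This hides hydroperoxide and hydroxyl together in one robust ether and turns the C3 configuration into a matter of substitution with inversion, so 16 must carry the opposite sense at C3. The forward step needs a promoter that activates the ring oxygen without ionising C3 to a free cation or drawing in the nearby alkene.

16 to 12 and 13. The C5=CH2 bond of 16 is cut back to the C5 carbonyl of 15, this is taken to the C5 carbinol of 14, and then the C5–C6 bond is cut. The skeleton divides into a C1–C5 piece holding the oxetane and a C6–C13 piece holding C7; the carbinol centre of 14 is transient and needs no control. Carbonyl groups β to the oxetane oxygen must meet no acid and no more base than an addition or an olefination requires.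

12 to 10. The aldehyde carbon C5 of 12 is returned to the alcohol level of 11, and the hydroxyl is capped as the benzyl ether of 10. A benzyl ether survives the basic ylide chemistry that precedes it and leaves by neutral hydrogenolysis, which an oxetane tolerates.

10 to 6 and 7. The O–C1 and C1–C2 bonds of 10 are cut to reach 9, and the O–C2 and C2–C3 bonds of 9 are cut to reach 6; both CH2 groups come from 8, made from 7. The whole C1–C5 fragment with its stereocentre thus derives from an achiral methyl ketone in one flask. The forward step needs a catalyst that distinguishes the methyl side from the CH2CH2OBn side of 6.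

13 to 2 and 1. The carbon–magnesium bond of 13 goes back to the C6–Br bond of 5 and the C6–OH bond of 4, and the C8–C9 bond of 4 is cut to give 2 and 3, the latter from 1. C7 is bought in. Coupling occurs at the CH2Br carbon of 2 while its CH2OH carbon becomes C6, so the S descriptor of 2 becomes R in 4 without any bond at C7 being touched.

## Other disconnections considered

Alternative 1: The cut runs through C4–C5 and O–C3, so the ring is assembled from a C5 peroxycarbenium fragment and a C3–C4 alkene.
- Forward step: SnCl4 would ionise the silylperoxy ketal A2 (triethyl{[(2RS,4R)-2-methoxy-4-methyl-10-phenyldecan-2-yl]peroxy}silane). The CH2 of the alkene A3 (tert-butyl[(3-methylbut-3-en-1-yl)oxy]diphenylsilane) would attack the cationic C5, and the silylperoxy oxygen would trap the tertiary cation at C3. The product would be A1 (tert-butyl{2-[(3S,5S)-3,5-dimethyl-5-[(2R)-2-methyl-8-phenyloctyl]-1,2-dioxolan-3-yl]ethoxy}diphenylsilane).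
- In its favour: it is the most convergent option. Ring and both quaternary carbons arise in one step, A3 is one step from a cheap alcohol, A2 should be reachable from 13 in about three steps, and no iodine or tin is involved.
- Against it: neither C3 nor C5 is set by anything. Both partners are flat at the reacting carbons and C7 is remote, so all four C3/C5 combinations are to be expected. The cis/trans preference should be small because each carbon carries CH3 and CH2R. The wanted isomer would be a minor part of a mixture that is hard to separate. The tertiary cation at C3 can also lose a proton instead of closing.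
- Comparison: on step economy and convergence this alternative is the equal or the better of the chosen plan, and it avoids the β-peroxy radical. On structure the chosen plan is better, since C3 is fixed absolutely and only C5 is left open (two isomers, not four).

Alternative 2: The cut is at O–C5 and O–C3 with the carbon chain intact as the enone A4 ((3E,6R)-4,6-dimethyl-12-phenyldodec-3-en-2-one).
- Forward step: the cinchona-derived primary amine salt would form the iminium ion, H2O2 would add to the β-carbon, and the hydroperoxide would close on the carbonyl. The product would be A5 ((5S)-3,5-dimethyl-5-[(2R)-2-methyl-8-phenyloctyl]-1,2-dioxolan-3-ol) as anomers. Activation of the anomeric hydroxyl and Lewis-acid-mediated addition of a silyl ketene acetal to the C3 peroxycarbenium ion would then lead to 21 directly.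
- In its favour: C5 would be set by the catalyst, the acetate arm would arrive at the right oxidation level, aqueous H2O2 replaces the anhydrous reagent, and the sequence is the shortest of all.
- Against it: the β-carbon of A4 is fully substituted. Conjugate addition that creates a tetrasubstituted C–O centre lies outside the β-monosubstituted enones on which this catalysis rests. The catalyst would have to tell CH3 from CH2R, and E/Z isomerisation of A4 through a dienamine would erase the information. C3 would then be set late on a nearly planar cation, biased only by the CH3/CH2R difference at C5.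
- Comparison: it is better on step economy and endgame, and equal in leaving one ring stereocentre under weak substrate control. It is worse in that its stereodefining step relies on an untested substrate class, whereas C3 in the chosen plan comes from a stereospecific substitution.

Alternative 3: The cut is the O–O bond.
- Forward step: tetravalent lead in Pb(OAc)4 would oxidise both hydroperoxide groups of A6 ((3S,5S,7R)-3,5-dihydroperoxy-3,5,7-trimethyl-13-phenyltridecan-1-ol) to peroxyl radicals. These would join to a cyclic tetroxide that loses O2 and leaves the ring O–O bond of A7 (2-[(3S,5S)-3,5-dimethyl-5-[(2R)-2-methyl-8-phenyloctyl]-1,2-dioxolan-3-yl]ethan-1-ol, the same substance as 19).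
- In its favour: no C–O bond is made or broken in the closure, so both stereocentres pass through unchanged; on this point it is better than the chosen key step. The product is 19 itself, so iodine, tin and the β-peroxy radical are avoided.
- Against it: the burden moves to A6, which needs two tertiary hydroperoxides of defined configuration. C3 could come from the same oxetane opening as in 17, but C5 would need a second enantioenriched oxetane or an unselective cobalt-catalysed hydroperoxidation of 17. The tetroxide can also fragment to alkoxyl radicals that undergo β-scission, lead tetraacetate attacks the free primary alcohol, and a bis(hydroperoxide) is the most hazardous intermediate of any plan.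
- Comparison: it is equal on C3, at best equal on C5, at least one step longer, and expected to pass less material. It is better only in sparing the deiodination.

Key step: step 10

Remark on the chemistry (assumption): in step 3 the (S)-binaphthoxide catalyst is written as the antipode that delivers the (S)-epoxide 9; if the facial sense for this ketone is the reverse, the (R)-ligand is used and nothing else changes.

## Route

Step 1
Reactants: 1 (5-bromopentyl)benzene; 2 (2S)-3-bromo-2-methylpropan-1-ol
Product: 4 (2R)-2-methyl-8-phenyloctan-1-ol, via (5-phenylpentyl)magnesium bromide 3 (not isolated)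
Conditions: Mg, THF, 40 °C (1 → 3, 3 equiv); then 2, Li2CuCl4 (3 mol %), THF, −20 °C → rt; aq NH4Cl
Reagents that add atoms: none
Why: Copper-catalysed Kochi-type coupling of a primary Grignard reagent with a primary bromide; the first equivalent of 3 converts the hydroxyl into its alkoxide, so no protecting group is needed. The stereocentre is a bystander next to the reacting CH2Br and keeps its geometry, the descriptor changing from S to R by priority only.

Step 2
Reactants: 4 (2R)-2-methyl-8-phenyloctan-1-ol
Product: 5 [(7R)-8-bromo-7-methyloctyl]benzene
Conditions: CBr4, PPh3, CH2Cl2, 0 °C → rt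
Reagents that add atoms: carbon tetrabromide, BrC(Br)(Br)Br
Why: Appel bromination, an SN2 displacement at the primary carbinol carbon; the adjacent stereocentre bears no leaving group and cannot be affected.

Step 3
Reactants: 6 4-(benzyloxy)butan-2-one; 7 trimethylsulfoxonium iodide
Product: 10 (2R)-2-[2-(benzyloxy)ethyl]-2-methyloxetane, via dimethylsulfoxonium methylide 8 (not isolated), via (2S)-2-[2-(benzyloxy)ethyl]-2-methyloxirane 9 (not isolated)
Conditions: NaH, THF, reflux (7 → 8); 6, LaLi3[(S)-binaphthoxide]3 (5 mol %), (2,4,6-(MeO)3C6H2)3P=O (5 mol %), 5 Å MS, THF, rt; then further 8 and catalyst, 45 °C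
Reagents that add atoms: none
Why: Catalytic asymmetric Corey–Chaykovsky methylene transfer: the heterobimetallic catalyst binds ketone and ylide and delivers CH2 to one face of the methyl ketone, setting the C3 stereocentre in 9. A second ylide opens 9 at its CH2 and the γ-alkoxide displaces DMSO (4-exo-tet) without touching the C–O stereocentre. The catalyst expands the major epoxide enantiomer faster, so the enantiomeric purity of 10 should exceed that of 9.

Step 4
Reactants: 10 (2R)-2-[2-(benzyloxy)ethyl]-2-methyloxetane
Product: 11 2-[(2S)-2-methyloxetan-2-yl]ethan-1-ol
Conditions: H2 (1 atm), 10% Pd/C, EtOAc, rt; solvent removed cold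
Reagents that add atoms: none
Why: Neutral hydrogenolysis of the benzyl ether; the oxetane has no benzylic or allylic C–O bond and is inert. The descriptor changes from R to S by priority only.

Step 5
Reactants: 11 2-[(2S)-2-methyloxetan-2-yl]ethan-1-ol
Product: 12 2-[(2R)-2-methyloxetan-2-yl]acetaldehyde
Conditions: Dess–Martin periodinane, NaHCO3, CH2Cl2, 0 °C; filtered through a short silica pad and used at once as a dried solution
Reagents that add atoms: none
Why: Dess–Martin oxidation under bicarbonate buffer is neither acidic nor basic, so the oxetane is opened neither by acid nor by E1cB elimination from the new aldehyde. The small, volatile aldehyde is not stored.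

Step 6
Reactants: 5 [(7R)-8-bromo-7-methyloctyl]benzene; 12 2-[(2R)-2-methyloxetan-2-yl]acetaldehyde
Product: 14 (2RS,4R)-4-methyl-1-[(2R)-2-methyloxetan-2-yl]-10-phenyldecan-2-ol, via [(2R)-2-methyl-8-phenyloctyl]magnesium bromide 13 (not isolated)
Conditions: Mg, THF, 45 °C (5 → 13); then 12, THF, −78 → 0 °C; aq NH4Cl
Reagents that add atoms: none
Why: Grignard addition to an aldehyde, run cold so that addition outruns enolisation. The new carbinol centre is not controlled and need not be, since it is oxidised in the next step.

Step 7
Reactants: 14 (2RS,4R)-4-methyl-1-[(2R)-2-methyloxetan-2-yl]-10-phenyldecan-2-ol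
Product: 15 (4R)-4-methyl-1-[(2R)-2-methyloxetan-2-yl]-10-phenyldecan-2-one
Conditions: Dess–Martin periodinane, NaHCO3, CH2Cl2, 0 °C → rt
Reagents that add atoms: none
Why: Buffered Dess–Martin oxidation merges both carbinol epimers into one ketone; C7 is β to the carbonyl and cannot epimerise.

Step 8
Reactants: 15 (4R)-4-methyl-1-[(2R)-2-methyloxetan-2-yl]-10-phenyldecan-2-one
Product: 16 (2S)-2-methyl-2-[(4R)-4-methyl-2-methylidene-10-phenyldecyl]oxetane
Conditions: Ph3PCH3Br (1.5 equiv), KOtBu (1.4 equiv), THF, 0 °C → rt
Reagents that add atoms: methyltriphenylphosphonium bromide, C[P+](c1ccccc1)(c1ccccc1)c1ccccc1.[Br-]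
Why: Wittig methylenation of an unhindered ketone flanked by two CH2 groups; at 0 °C with little excess ylide, addition should outrun enolisation, which could otherwise open the oxetane by E1cB.

Step 9
Reactants: 16 (2S)-2-methyl-2-[(4R)-4-methyl-2-methylidene-10-phenyldecyl]oxetane
Product: 17 (3R,7R)-3-hydroperoxy-3,7-dimethyl-5-methylidene-13-phenyltridecan-1-ol
Conditions: anhydrous H2O2 in Et2O (10 equiv), TMSOTf (0.2 equiv), −78 → 0 °C; small scale, behind a shield
Reagents that add atoms: hydrogen peroxide, OO
Why: Lewis-acid-promoted perhydrolysis of a 2,2-disubstituted oxetane: the silylated ring oxygen leaves as H2O2 attacks the tertiary carbon from the opposite side in a tight SN2-like process. C3 is inverted to the required sense and the C1 hydroxyl is released. Excess H2O2 suppresses capture of a second oxetane by the product, and the low temperature holds back free-cation formation.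

Step 10
Reactants: 17 (3R,7R)-3-hydroperoxy-3,7-dimethyl-5-methylidene-13-phenyltridecan-1-ol
Product: 18 2-[(3S,5S)-5-(iodomethyl)-3-methyl-5-[(2R)-2-methyl-8-phenyloctyl]-1,2-dioxolan-3-yl]ethan-1-ol
Conditions: N-iodosuccinimide (1.3 equiv), CH2Cl2, 0 °C, dark; C5 epimer removed by chromatography
Reagents that add atoms: N-iodosuccinimide, O=C1CCC(=O)N1I
Why: N-Iodosuccinimide transfers iodonium to the electron-rich 1,1-disubstituted alkene; the bridged ion carries most of its positive charge on the fully substituted carbon C5, and the terminal oxygen of the C3 hydroperoxide opens it there, anti to iodine, forming the O–C5 bond while the proton ends on succinimide. The closest known reaction type is the halonium- or mercury-induced cyclisation of unsaturated hydroperoxides, the peroxide counterpart of iodoetherification. The 1,2-dioxolane ring closes in the 5-exo mode; 6-endo attack at the CH2 terminus would require anti-Markovnikov opening and is not expected. The new stereocentre C5 is controlled only by C3: in a chair-like transition state (O, O, C3, C4, C5 and the alkene CH2) the C3 methyl should sit pseudo-axial and the slightly larger CH2CH2OH pseudo-equatorial, which places the iodomethyl group cis to the hydroxyethyl arm as in 18. This preference is weak because the two C3 substituents differ little in size, so the C5 epimer will form as well and is separated at this stage. The step also needs chemoselectivity between hydroperoxide and C1 hydroxyl: the hydroperoxide is the better nucleophile (α-effect) and closes a five-membered ring, whereas the hydroxyl could only close a six-membered ether, and under these non-acidic conditions the closure is irreversible. C3 and C7 are not touched.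

Step 11
Reactants: 18 2-[(3S,5S)-5-(iodomethyl)-3-methyl-5-[(2R)-2-methyl-8-phenyloctyl]-1,2-dioxolan-3-yl]ethan-1-ol
Product: 19 2-[(3S,5S)-3,5-dimethyl-5-[(2R)-2-methyl-8-phenyloctyl]-1,2-dioxolan-3-yl]ethan-1-ol
Conditions: Bu3SnH (10 equiv, ca. 2 M), Et3B (0.2 equiv), air, toluene, 0 °C
Reagents that add atoms: none
Why: Radical-chain hydrodeiodination; the primary radical is β to the peroxide and could close to an epoxide with O–O cleavage. The hydrogen donor is therefore used at high concentration and low temperature so that bimolecular hydrogen transfer outpaces that unimolecular collapse. The radical carbon is not a stereocentre, so C3, C5 and C7 are unchanged.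

Step 12
Reactants: 19 2-[(3S,5S)-3,5-dimethyl-5-[(2R)-2-methyl-8-phenyloctyl]-1,2-dioxolan-3-yl]ethan-1-ol
Product: 20 2-[(3R,5S)-3,5-dimethyl-5-[(2R)-2-methyl-8-phenyloctyl]-1,2-dioxolan-3-yl]acetic acid
Conditions: TEMPO (0.2 equiv), PhI(OAc)2 (2.5 equiv), MeCN–H2O (1:1), rt
Reagents that add atoms: water, O
Why: Oxoammonium-mediated oxidation of the primary alcohol to the aldehyde, whose hydrate is oxidised on to the acid. No metal, reductant or base is present, so the O–O bond, the phenyl ring and the β-peroxy carbonyl intermediate survive. The C3 descriptor changes from S to R by priority only.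

Step 13
Reactants: 20 2-[(3R,5S)-3,5-dimethyl-5-[(2R)-2-methyl-8-phenyloctyl]-1,2-dioxolan-3-yl]acetic acid
Product: 21 methyl 2-[(3R,5S)-3,5-dimethyl-5-[(2R)-2-methyl-8-phenyloctyl]-1,2-dioxolan-3-yl]acetate
Conditions: TMSCHN2 (1.5 equiv), MeOH–toluene (1:3), 0 °C
Reagents that add atoms: (trimethylsilyl)diazomethane, C[Si](C)(C)C=[N+]=[N-]
Why: O-Methylation of the carboxylic acid through a methyldiazonium carboxylate ion pair; no base is present, so the α-CH2 is never deprotonated and the peroxide cannot be lost by β-elimination.

## Compound list

1 | (5-bromopentyl)benzene | BrCCCCCc1ccccc1 | starting material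
2 | (2S)-3-bromo-2-methylpropan-1-ol | OC[C@H](C)CBr | starting material
3 | (5-phenylpentyl)magnesium bromide | Br[Mg]CCCCCc1ccccc1 | intermediate (not isolated)
4 | (2R)-2-methyl-8-phenyloctan-1-ol | OC[C@H](C)CCCCCCc1ccccc1 | intermediate
5 | [(7R)-8-bromo-7-methyloctyl]benzene | BrC[C@H](C)CCCCCCc1ccccc1 | intermediate
6 | 4-(benzyloxy)butan-2-one | CC(=O)CCOCc1ccccc1 | starting material
7 | trimethylsulfoxonium iodide | C[S+](C)(C)=O.[I-] | starting material
8 | dimethylsulfoxonium methylide | C[S+](C)(=O)[CH2-] | intermediate (not isolated)
9 | (2S)-2-[2-(benzyloxy)ethyl]-2-methyloxirane | O1C[C@]1(C)CCOCc2ccccc2 | intermediate (not isolated)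
10 | (2R)-2-[2-(benzyloxy)ethyl]-2-methyloxetane | O1CC[C@]1(C)CCOCc2ccccc2 | intermediate
11 | 2-[(2S)-2-methyloxetan-2-yl]ethan-1-ol | O1CC[C@]1(C)CCO | intermediate
12 | 2-[(2R)-2-methyloxetan-2-yl]acetaldehyde | O1CC[C@]1(C)CC=O | intermediate
13 | [(2R)-2-methyl-8-phenyloctyl]magnesium bromide | Br[Mg]C[C@H](C)CCCCCCc1ccccc1 | intermediate (not isolated)
14 | (2RS,4R)-4-methyl-1-[(2R)-2-methyloxetan-2-yl]-10-phenyldecan-2-ol | O1CC[C@]1(C)CC(O)C[C@H](C)CCCCCCc2ccccc2 | intermediate
15 | (4R)-4-methyl-1-[(2R)-2-methyloxetan-2-yl]-10-phenyldecan-2-one | O1CC[C@]1(C)CC(=O)C[C@H](C)CCCCCCc2ccccc2 | intermediate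
16 | (2S)-2-methyl-2-[(4R)-4-methyl-2-methylidene-10-phenyldecyl]oxetane | O1CC[C@]1(C)CC(=C)C[C@H](C)CCCCCCc2ccccc2 | intermediate
17 | (3R,7R)-3-hydroperoxy-3,7-dimethyl-5-methylidene-13-phenyltridecan-1-ol | OCC[C@@](OO)(C)CC(=C)C[C@H](C)CCCCCCc1ccccc1 | intermediate
18 | 2-[(3S,5S)-5-(iodomethyl)-3-methyl-5-[(2R)-2-methyl-8-phenyloctyl]-1,2-dioxolan-3-yl]ethan-1-ol | OCC[C@@]1(C)C[C@](CI)(C[C@H](C)CCCCCCc2ccccc2)OO1 | intermediate
19 | 2-[(3S,5S)-3,5-dimethyl-5-[(2R)-2-methyl-8-phenyloctyl]-1,2-dioxolan-3-yl]ethan-1-ol | OCC[C@@]1(C)C[C@](C)(C[C@H](C)CCCCCCc2ccccc2)OO1 | intermediate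
20 | 2-[(3R,5S)-3,5-dimethyl-5-[(2R)-2-methyl-8-phenyloctyl]-1,2-dioxolan-3-yl]acetic acid | OC(=O)C[C@@]1(C)C[C@](C)(C[C@H](C)CCCCCCc2ccccc2)OO1 | intermediate
21 | methyl 2-[(3R,5S)-3,5-dimethyl-5-[(2R)-2-methyl-8-phenyloctyl]-1,2-dioxolan-3-yl]acetate | COC(=O)C[C@@]1(C)C[C@](C)(C[C@H](C)CCCCCCc2ccccc2)OO1 | target

## Step count and least certain steps

Total: 13 steps. Longest linear sequence: 11 steps (steps 3 to 13, from 6); the side-chain branch (steps 1 and 2) joins at step 6. All peroxide-containing compounds from 17 onward are to be handled on a small scale, cold and behind a shield.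

Step 10 (key step). The most likely failure is poor facial discrimination in the ring closure, because the two C3 substituents that steer it are nearly the same size, so much material may go to the C5 epimer. Capture of the iodonium ion by the C1 hydroxyl and oxidative loss of the hydroperoxide to the iodinating agent are lesser concerns. The fallback sets out from 17 and returns at 18. Cycloperoxymercuration with Hg(OAc)2 in CH2Cl2 would give the organomercurial {[(3S,5S)-5-(2-hydroxyethyl)-5-methyl-3-[(2R)-2-methyl-8-phenyloctyl]-1,2-dioxolan-3-yl]methyl}mercury acetate F1. Divalent mercury is a softer electrophile that does not oxidise the hydroperoxide, and with a trace of HClO4 its addition is reversible, which gives the C5 ratio a second chance under thermodynamic control. Iododemercuration of F1 with iodine then gives 18.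

Step 11. The primary radical formed on iodine abstraction may attack the neighbouring peroxide oxygen and open the ring to an epoxide before it meets the hydrogen donor. The fallback sets out from 16 and returns at 19, and never creates a carbon radical β to a peroxide. Cobalt-catalysed hydrosilylperoxidation of the alkene (Co(acac)2, Et3SiH, O2) would place a silyl peroxide on C5 and a hydrogen on the CH2, giving (2R)-2-{(2RS,4R)-2,4-dimethyl-10-phenyl-2-[(triethylsilyl)peroxy]decyl}-2-methyloxetane F2. Fluoride (Bu4NF, AcOH) would free the hydroperoxide (2R)-2-[(2RS,4R)-2-hydroperoxy-2,4-dimethyl-10-phenyldecyl]-2-methyloxetane F3. A catalytic Lewis acid (TMSOTf or Yb(OTf)3, CH2Cl2, cold) would then let that hydroperoxide open the oxetane at C3 in a 5-exo closure with inversion. This gives 19 and its C5 epimer, which are separated.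

Step 9. Activation of the oxetane may go beyond the tight SN2-like opening to a free tertiary cation, which would erode the C3 configuration, and the 1,1-disubstituted alkene two carbons away may take part in that cation or be attacked by the acid. The fallback sets out from 16 and returns at 18, and reverses the order of the two C–O bond formations. Iodohydroperoxidation of the alkene with N-iodosuccinimide and ethereal H2O2 (halohydroperoxidation of the Kopecky type, no acid present) would give (2R)-2-[(2RS,4R)-2-hydroperoxy-2-(iodomethyl)-4-methyl-10-phenyldecyl]-2-methyloxetane F4. A catalytic Lewis acid would then induce the intramolecular 5-exo opening of the oxetane at C3 with inversion. Because that closure is intramolecular and the alkene is already consumed, it should be faster and cleaner than the intermolecular perhydrolysis. It gives 18 and its C5 epimer.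

Step 3. The β-benzyloxy group may chelate the lanthanum–lithium catalyst and spoil the discrimination between the two ketone faces, and the basic ylide may expel benzyl alcohol from the β-alkoxy ketone. The fallback sets out from 6 and returns at 10 by a Sharpless sequence.
- Horner–Wadsworth–Emmons reaction with triethyl phosphonoacetate and NaH would give, after removal of the Z isomer, ethyl (2E)-5-(benzyloxy)-3-methylpent-2-enoate F5.
- Reduction with i-Bu2AlH would give (2E)-5-(benzyloxy)-3-methylpent-2-en-1-ol F6.
- Sharpless epoxidation (Ti(OiPr)4, L-(+)-diethyl tartrate, t-BuOOH, 4 Å MS, −20 °C) would give [(2S,3S)-3-[2-(benzyloxy)ethyl]-3-methyloxiran-2-yl]methanol F7, by analogy with the facial sense known for E-configured 3-methylalk-2-en-1-ols.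
- NaAlH2(OCH2CH2OMe)2 would deliver hydride to C2 and give (3R)-5-(benzyloxy)-3-methylpentane-1,3-diol F8.
- One-pot treatment with KOtBu and TsCl would form (3S)-5-(benzyloxy)-3-hydroxy-3-methylpentyl 4-methylbenzenesulfonate F9, and a second equivalent of KOtBu would close it to 10 with retention at the tertiary carbon.

## Further compounds

F1 | step 10 | {[(3S,5S)-5-(2-hydroxyethyl)-5-methyl-3-[(2R)-2-methyl-8-phenyloctyl]-1,2-dioxolan-3-yl]methyl}mercury acetate | OCC[C@@]1(C)C[C@](C[Hg]OC(C)=O)(C[C@H](C)CCCCCCc2ccccc2)OO1
F2 | step 11 | (2R)-2-{(2RS,4R)-2,4-dimethyl-10-phenyl-2-[(triethylsilyl)peroxy]decyl}-2-methyloxetane | O1CC[C@]1(C)CC(C)(OO[Si](CC)(CC)CC)C[C@H](C)CCCCCCc2ccccc2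
F3 | step 11 | (2R)-2-[(2RS,4R)-2-hydroperoxy-2,4-dimethyl-10-phenyldecyl]-2-methyloxetane | O1CC[C@]1(C)CC(C)(OO)C[C@H](C)CCCCCCc2ccccc2
F4 | step 9 | (2R)-2-[(2RS,4R)-2-hydroperoxy-2-(iodomethyl)-4-methyl-10-phenyldecyl]-2-methyloxetane | O1CC[C@]1(C)CC(CI)(OO)C[C@H](C)CCCCCCc2ccccc2
F5 | step 3 | ethyl (2E)-5-(benzyloxy)-3-methylpent-2-enoate | CCOC(=O)/C=C(\C)CCOCc1ccccc1
F6 | step 3 | (2E)-5-(benzyloxy)-3-methylpent-2-en-1-ol | OC/C=C(\C)CCOCc1ccccc1
F7 | step 3 | [(2S,3S)-3-[2-(benzyloxy)ethyl]-3-methyloxiran-2-yl]methanol | OC[C@@H]1O[C@@]1(C)CCOCc2ccccc2
F8 | step 3 | (3R)-5-(benzyloxy)-3-methylpentane-1,3-diol | OCC[C@](O)(C)CCOCc1ccccc1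
F9 | step 3 | (3S)-5-(benzyloxy)-3-hydroxy-3-methylpentyl 4-methylbenzenesulfonate | Cc1ccc(cc1)S(=O)(=O)OCC[C@](O)(C)CCOCc2ccccc2
A1 | alternative 1 | tert-butyl{2-[(3S,5S)-3,5-dimethyl-5-[(2R)-2-methyl-8-phenyloctyl]-1,2-dioxolan-3-yl]ethoxy}diphenylsilane | CC(C)(C)[Si](c1ccccc1)(c1ccccc1)OCC[C@@]1(C)C[C@](C)(C[C@H](C)CCCCCCc2ccccc2)OO1
A2 | alternative 1 | triethyl{[(2RS,4R)-2-methoxy-4-methyl-10-phenyldecan-2-yl]peroxy}silane | CC[Si](CC)(CC)OOC(C)(OC)C[C@H](C)CCCCCCc1ccccc1
A3 | alternative 1 | tert-butyl[(3-methylbut-3-en-1-yl)oxy]diphenylsilane | CC(=C)CCO[Si](c1ccccc1)(c1ccccc1)C(C)(C)C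
A4 | alternative 2 | (3E,6R)-4,6-dimethyl-12-phenyldodec-3-en-2-one | CC(=O)/C=C(\C)C[C@H](C)CCCCCCc1ccccc1
A5 | alternative 2 | (5S)-3,5-dimethyl-5-[(2R)-2-methyl-8-phenyloctyl]-1,2-dioxolan-3-ol (C3 anomers) | CC1(O)C[C@](C)(C[C@H](C)CCCCCCc2ccccc2)OO1
A6 | alternative 3 | (3S,5S,7R)-3,5-dihydroperoxy-3,5,7-trimethyl-13-phenyltridecan-1-ol | OCC[C@@](OO)(C)C[C@](C)(C[C@H](C)CCCCCCc1ccccc1)OO
A7 | alternative 3 | 2-[(3S,5S)-3,5-dimethyl-5-[(2R)-2-methyl-8-phenyloctyl]-1,2-dioxolan-3-yl]ethan-1-ol | OCC[C@@]1(C)C[C@](C)(C[C@H](C)CCCCCCc2ccccc2)OO1
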